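The trap in these flasks is to judge the first exchange by its speed: its forward half-life in larch, 14 min, is shorter than the run of 50 min, yet what that step makes it can take back.

    starting complex + incoming ligand ⇌ leaving ligand + complex with one exchanged (K1 = 0.62, k1 = 0.0088 M⁻¹ s⁻¹, Ea1 = 70.0 kJ mol⁻¹, ΔH1 = −44.0 kJ mol⁻¹)
    complex with one exchanged + incoming ligand ⇌ leaving ligand + complex with two exchanged (K2 = 0.17, k2 = 0.024 M⁻¹ s⁻¹, Ea2 = 50.0 kJ mol⁻¹, ΔH2 = 5.00 kJ mol⁻¹)
    complex with two exchanged + incoming ligand ⇌ idle adduct, settled at all times (K3 = 15 M⁻¹, ΔH3 = −4.00 kJ mol⁻¹)
    complex with one exchanged → side product (k4 = 6.8 × 10⁻⁴ s⁻¹, Ea4 = 100 kJ mol⁻¹)
    (constants at 70 °C)

| setting | birch | larch | alder |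
|---|---|---|---|
| starting complex | 0.10 M (in portions, 3) | 0.10 M (in portions, 3) | 0.10 M (in portions, 3) |
| incoming ligand | 0.0950 M | 0.0950 M | 0.0950 M |
| leaving ligand | 0.0500 M | 0.0500 M | 0.0500 M |
| temperature | 120 °C | 70 °C | 95 °C |
| time | 50 min | 50 min | 50 min |
| remark | the portions of starting complex follow each other after 6.0 min, the first at the start | the portions of starting complex follow each other after 6.0 min, the first at the start | the portions of starting complex follow each other after 6.0 min, the first at the start |

- which of these there is most of at the end, counted by the starting complex in it, birch (side product / complex with one exchanged / starting complex / complex with two exchanged)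
- which of these there is most of at the end, counted by the starting complex in it, larch (side product / complex with one exchanged / starting complex / complex with two exchanged)
- which of these there is most of at the end, counted by the starting complex in it, alder (side product / complex with one exchanged / starting complex / complex with two exchanged)
- final amount of the leader among these, as a percentage of the starting complex charged, in birch
- final amount of the leader among these, as a percentage of the starting complex charged, in larch
- final amount of the leader among these, as a percentage of the starting complex charged, in alder

- for complex with two exchanged the idle adduct is counted in
- at 70 °C the constants are as listed, elsewhere as the activation energies and enthalpies make them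

We freeze what barely moves. Suppose the complex with one exchanged and the complex with two exchanged stay small, so that each incoming ligand consumed becomes one side product and frees one leaving ligand; then, once the last portion is in, starting complex minus incoming ligand stays at 0.00500 M, far less than the charge, and the two fall together. Let c_M be the charge of starting complex, c_L that of leaving ligand, and u the fraction of c_M still present as starting complex. Let k_d be the constant of the loss to side product, and K and k_f the balance and forward constants of the first exchange, each at the flask's temperature. Let t′ be the run less the mean wait of the portions, 6.0 min. The loss then integrates to one dimensionless number N:

N = k_d K t′ / (1 + k_d K / (k_f c_L)) = (1 + c_L/c_M)(1/u − 1) + ln u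

Here 1 + c_L/c_M is 1.50. We call N the drain number: the run counted in the time the loss needs at equal ligands, cut down by the return of the complex with one exchanged to starting complex, a pre-equilibrium only partly kept. Solving for u by hand gives:

birch: N = 8.93, u = 12.0%

larch: N = 0.568, u = 57.3%

alder: N = 2.50, u = 28.5%

So we commit to side product leading in birch at 88.0% and in alder at 71.5%, and to starting complex leading in larch at 57.3%. One number is not enough for the side product in larch, though: N takes the intermediates to be small and does not test that, so in larch we commit the 42.7% that has left the starting complex to side product and intermediates together, not to side product by itself.

The forecast named side product at 86% in birch, starting complex at 51% in larch and side product at 72% in alder, holding that “the high-activation-energy drain from the once-exchanged complex to side product wins” at the higher temperatures. The simulation gives side product at 86.8% in birch, starting complex at 56.2% in larch and side product at 70.0% in alder, with side product in larch at 28.0%.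

A neighbour of alder charged with 0.25 M of starting complex keeps alder's temperature and leaving ligand, so N stays 2.50, but incoming ligand, charge c_X, is now the limiting reagent, and the frozen difference d′ is 0.155 M. With a = (c_L + c_X)/d′ = 0.935, the same integration leaves, for small remainders, this fraction of incoming ligand:

x = exp(−(N + (1 + a) ln(c_M/d′))/a) = 2.56%

That makes side product 37.0% of the complex charged. The neighbour flask gives 2.04% of its incoming ligand left, 37.1% side product, and starting complex in the lead at 62.8%.

The constants used here were set for the occasion; what happens was integrated by code.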